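The readings are simulated with constants of no real substance; scatter was added.

A closed, stirred flask at constant volume and temperature receives substrate, and the six new flasks differ in their charge.

| flask | substrate | remark | time |
|---|---|---|---|
| noon | 0.048 M | run made earlier |  |
| dusk | 0.15 M | run made earlier |  |
| north | 0.051 M |  | 10 h |
| north-east | 0.080 M |  | 10 h |
| south-east | 0.012 M |  | 10 h |
| south | 0.20 M |  | 10 h |
| west | 0.10 M |  | 10 h |
| south-west | 0.015 M |  | 10 h |

| run | time / h | ring / % | substrate / % |
|---|---|---|---|
| noon | 0.833 | 43.8 | 2.6 |
| noon | 2.50 | 45.4 | 0.6 |
| noon | 5.00 | 44.9 | 0.9 |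
| noon | 8.00 | 45.2 | 1.4 |
| noon | 10.0 | 45.0 | 0.5 |
| dusk | 0.833 | 22.9 | 1.5 |
| dusk | 2.50 | 25.0 | 0 |
| dusk | 5.00 | 23.2 | 0.6 |
| dusk | 8.00 | 23.2 | 0.1 |
| dusk | 10.0 | 23.6 | 1.0 |

(each reading ± 0.5 percentage points)

* ranking by amount of ring, in percent of the substrate charged, from high to low, at 10 h (north / north-east / south-east / south / west / south-west)
* the same order at 30 min (north / north-east / south-east / south / west / south-west)
* the amount of ring, in percent of the substrate charged of the flask you put first, at 10 h
* the amount of ring, in percent of the substrate charged of the flask you put last, at 10 h

- what was read earlier has a scatter of 0.5 percentage points, one standard deviation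

Take the ledger of the substrate at 10.0 h, in fractions of the charge. Noon books 0.5% as substrate, 45.0% as ring and 54.5% as unread remainder. Dusk books 1.0%, 23.6% and 75.4%. The remainder is larger at dusk than at noon, and the dusk charge is 3.12 times the noon charge. From 2.50 h the noon ring readings move within the scatter.

So I book the substrate under two heads: closure, first order in substrate, and a loss, second order. Let u be the charge divided by a constant charge, to be read off the runs. Summed over a run, the ring fraction is then ln(1+u)/u. Noon gives u = 3.18, so 0.0151 M. Dusk gives u = 10.3, so 0.0146 M. Their mean, 0.0149 M, is the scale charge, the fitted charge by which this reckoning divides every charge.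

It is the zero of the scale: for a flask charged there the reckoning books 69.3% to ring. South-west stands at 1.01 of it. I reckon 73.3% for south-east and 19.8% for south, with ring falling as the charge rises. At 30 min the books are still open, but I expect the same order.

The forecast, resting on “first-order ring closure competing with second-order oligomerisation”, gives south-east > south-west > north > north-east > west > south at 10 h, south-east > south-west > north > north-east > west > south at 30 min, 73% for the first flask and 20% for the last.

South-east, at 0.808 of the scale charge, gives 74.1% at 10 h and south gives 19.3%; the order is south-east > south-west > north > north-east > west > south, and at 30 min it is south-east > south-west > north > north-east > west > south.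

    substrate ⇌ ring (K = 45.0, k = 2.50 h⁻¹)
    2 substrate → open dimer (k = 47.0 L mol⁻¹ h⁻¹)
    substrate + open dimer → open trimer (k = 470 L mol⁻¹ h⁻¹)

At 10.0 h south-east holds substrate 1.59%, ring 74.1%, open dimer 2.69% and open trimer 21.7%. A flask like south-east but charged with 0.0048 M stands at 0.322 of the scale charge, which reckons to 86.7% ring, and that flask holds 87.4%.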